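(Readings and results were computed from invented constants, and the scatter is random.)

**Time first.** G carries no exchanged ligand, and Z, E, Q and X carry one to 4, each step taking one J and freeing one L.

in all of them: G 25 mM

|  | J | L | remark | time |
|---|---|---|---|---|
| summer | 62 mM | 25 mM | run made earlier |  |
| midnight | 82 mM | 25 mM | run made earlier |  |
| south | 100 mM | 25.0 mM |  | 3.0 h |
| west | 75.0 mM | 25.0 mM |  | 3.0 h |

| run | time / min | E / % | X / % | G / % |
|---|---|---|---|---|
| summer | 8.00 | 7.8 | 14.3 | 8.6 |
| summer | 15.0 | 7.9 | 14.8 | 8.1 |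
| summer | 25.0 | 7.0 | 14.7 | 7.9 |
| summer | 50.0 | 7.6 | 15.2 | 8.3 |
| summer | 90.0 | 8.7 | 14.9 | 8.5 |
| midnight | 8.00 | 2.5 | 34.8 | 2.3 |
| midnight | 15.0 | 3.0 | 39.6 | 0.6 |
| midnight | 25.0 | 1.3 | 40.5 | 1.7 |
| midnight | 50.0 | 1.7 | 41.7 | 1.3 |
| midnight | 90.0 | 2.1 | 41.2 | 1.6 |

(scatter of a reading: 0.5 percentage points)

1. which of these holds the largest part of the G at the end of south (X / Q / Z / E / G)
2. which of these holds the largest part of the G at the end of west (X / Q / Z / E / G)
3. amount of E at the end of west, in percent of the G charged

- a reading or a percentage of L counts all its forms, free or not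

**The ladder.** In summer, G already stood at 8.6 % by 8.00 min, and it ended at 8.5 %. In midnight, X was still rising, from 34.8 % at that time to 40.5 % at 25.0 min, and it then stayed near 41.2 %. The 3.0 h asked of south and west is 7.20 times that, so I expected to be reading a plateau.

**Sites left.** I took the plateau to mean that J was used up, and I reckoned with what remained rather than what was made. The sites left, s, is the fraction of the 4 sites per G still unexchanged once J has gone: 0.250 for west, where J is the limiting reagent. That is 1.00 site per G on average, which pointed to Q. It lies between midnight's 0.180 and summer's 0.380. South gives 0, which pointed to X. But s gives a mean and not a spread, so I had no figure of my own for E.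

**The forecast.** It named X for south and Q for west, with 3.2 % of E in west (range 2 % to 4.8 %): “West has J/G = 3, with X about 30% and Q about 50%, so Q leads.”

**The result.** West gave 3.98 % of E, inside that range, with Q leading at 56.4 %; south gave X at 97.0 %.

    Q + J → L + X (k = 0.120 L mol⁻¹ s⁻¹)
    Z + J → L + E (k = 0.570 L mol⁻¹ s⁻¹)
    E + J → L + Q (k = 1.50 L mol⁻¹ s⁻¹)
    G + J → L + Z (k = 0.490 L mol⁻¹ s⁻¹)
    D ⇌ L, rate k5*(cs5 - [L]) while solid is left; crystals form when [L] > cs5 (solubility = 14.0 mM, k = 0.0250 s⁻¹)

At 30.0 h, west still showed 3.98 % of E, with J at 0 %. Counting the sites left in west's mixture at 3.0 h gives 0.250, the s reckoned beforehand.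

**A neighbour.** With 62 mM of G and west's J, s is 0.698. That flask ended with J at 0 %, G the largest holder at 34.0 % with Z beside it at 33.6 %, and a counted s of 0.698.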